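The readings come from a simulation with constants of no real substance, noise included.

The product in the larch run rose more and more slowly, with 80.7% of the substrate still there at 80.0 min, so what I watched was the fall of the rate and not the substrate left.

the same everywhere: substrate 0.050 M; free catalyst 1 mol%
- larch: partner 2 equiv; protic impurity 0.025 M; the very flask that is asked about, followed so far
- flask: partner 2.00 equiv; protic impurity 0.0250 M; time 3.0 h

- larch (time / min: product / %, substrate / %): 4.00: 1.2, 97.4; 12.0: 5.3, 94.3; 20.0: 9.0, 92.6; 30.0: 11.0, 89.6; 40.0: 13.7, 86.7; 60.0: 15.7, 83.0; 80.0: 20.3, 80.7

(standard deviation of a reading: 1 percentage point)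

- amount of product in the flask at 3.0 h, in percent of the substrate charged
- amount of substrate in the flask at 3.0 h, in percent of the substrate charged

I asked where the rise must end, then how fast it gets there. If a rate sinks by the same factor in each equal span of time, the conversion still to come from a given moment is that moment's rate times the fall time, the time in which the rate sinks by a factor e. I called this the reach.

The product gained 4.7 percentage points from 20.0 min to 40.0 min and 6.6 points from there to 80.0 min. That gave a fall time of 84.8 min and 28.0% at 3.0 h.

The weak link was the fall time, built on differences of readings that each scatter by 1 point; the lost substrate, read alone, gave 44.4 min. Product and substrate summed to 101% at 80.0 min, so I averaged product and lost substrate, which gave conversions of 8.20%, 13.5% and 19.8%. The fall time became 57.7 min, and the reach, rate at 80.0 min times fall time, came to 6.4 points. By 3.0 h that meant 25.1% product and 74.9% substrate.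

The forecast said 27% product and 73% substrate, naming “pseudo-first-order catalyst death”. The flask gave 25.6% and 74.4%, under this scheme:

    substrate + partner + free catalyst ⇌ product + free catalyst, rate k1*[substrate]*[partner]*[free catalyst] forward; the back reaction follows from the equilibrium constant (K = 7.00 /M, k = 189 /M²/min)
    partner + protic impurity → quenched reagent (k = 0.758 /M/min)
    free catalyst ⇌ dormant form (K = 0.860, k = 0.128 /min)
    free catalyst → spent catalyst (k = 0.00371 /min)

That product lies 0.50 points above my figure. At 3.00 h the flask still held 37.2% of its catalyst free, with 32.4% in the dormant form and 30.4% spent. Left to 30.0 h, the same flask has gone 9.8 points past my conversion at 80.0 min, further than the reach of 6.4 points, and stands at 29.6% product with free catalyst at 1.50%.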